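Eudesmane numbering is used throughout: ring A = C1–C5 and C10, ring B = C5–C10, C11–C13 = the acrylic acid unit (C12 = carboxyl carbon), C14 = angular methyl, C15 = the oxygenated carbon on C4. The target is 22; compound numbers are those of the steps below.

## The problem

The target is a eudesmane, a trans-fused decalin with a quaternary C10 bearing the angular methyl, a trans ring-fusion hydrogen at C5 and an equatorial acrylic acid unit at C7; the configuration is 5R,7R,10R. Ring A holds a trisubstituted C3=C4 double bond directly beside the ring fusion, with the oxygenated C15 on C4. Routes that pass through a C4 cation or a C3 ketone must place this double bond afterwards and tend to give mixtures of the 3-ene, the 4-ene and the exocyclic 4(15)-ene. C7 is the only stereocentre outside the ring fusion, and it can steer C5 (1,3) and C10 (1,4) only through a chair in which its substituent is equatorial. Enolate alkylation of a C7-substituted cyclohexanone puts the incoming chain, not the methyl, axial at C10, which is the wrong epimer. Two primary allylic carbons (C12 and C15) carry oxygen at different oxidation levels and must be told apart. The (Z)-p-coumarate is the most fragile part: it isomerises to E under light, with nucleophiles and as its phenoxide, and it sits on an allylic ester that ionises with strong acid or zerovalent palladium, while the α-methylene acid is a Michael acceptor. The feature the plan exploits is twofold. Ring A is a cyclohexene whose double bond (C3=C4) lies next to the fusion carbon C5, which is the imprint of a [4+2] addition of a C2=C3–C4(C15)=C5 diene to the C1=C10 olefin. Ring B, with its single side chain at C7 and the methyl on C10, is the carbon skeleton of limonene, so cutting the ring double bond of limonene gives a chain whose two ends are C5 and C10.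

## Retrosynthesis

**22 ⇒ 14 + 15 + 17 (via 21, 20, 19, 18, 16).** The cinnamate Cα=Cβ bond and the acyl–O15 bond are cut, and C12 is taken back from the acid to a PMB-protected alcohol. The Z double bond is made on the substrate by olefination of phosphonoacetate 16 with aldehyde 17, not by acylation with a preformed (Z)-acid. Every activation of a (Z)-cinnamic acid (acyl pyridinium, phosphine) opens an addition–elimination path to the E isomer, whereas the olefination creates Z kinetically at −78 °C. C12 is raised to the acid only after this (18 → 19 → 20 → 21) under neutral or weakly acidic conditions, and the phenol is unmasked last (21 → 22). The precursor 14 has no ester, no acid and no Z-olefin. The forward steps must only leave the Z geometry and the allylic ester untouched.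

**14 ⇒ 13.** The C5–C10 and C1–C2 bonds are cut, the retron of an intramolecular Diels–Alder reaction. The neighbouring cut (C4–C5 and C1–C10, an annulation onto a cyclohexanone) leaves a C3 carbonyl that the target lacks and does not control C10. A cut of C5–C10 alone needs a ten-membered ring. The [4+2] cut places C3=C4 and C15 where they belong and forms both rings and both ring-fusion centres at once. The precursor 13 is an acyclic triene with a single stereocentre (C7). The forward reaction must give the trans ring fusion and must choose the diene face that puts the C7 substituent equatorial.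

**13 ⇒ 8 (via 11, 10, 9).** The C4–C15 and C3–C4 bonds and the C10=C1 double bond are cut. The diene needs C6 cis to C15 on the trisubstituted C4=C5 bond. A Wittig reaction with a disubstituted allylic ylide would give E/Z mixtures, and an aldol route to the α-vinyl enal gives the wrong geometry. Instead the aldehyde carbon C5 of 8 is turned into a gem-dibromo-olefin (9), whose two bromines are replaced one after the other with retention. Vinyl goes trans to C6 (10) and, after methylenation of the ketone (11), CH2OH goes cis to C6 (13). The geometry is thus set by the order of two stereoretentive steps. Keto aldehyde 8 has no olefin geometry at all.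

**8 ⇒ 1 (via 6, 5, 4).** The C5–C10 bond of the target is mentally re-formed as the ring double bond of a limonene: 8 is the oxidative cleavage product of epoxide 6. The C12 oxygen is taken back to the isopropenyl methyl of (R)-limonene 1, where allylic metalation is selective (4, then PMB ether 5). Limonene supplies C5–C14 (twelve of the fifteen skeletal carbons) and the C7 stereocentre. The ring is opened only so that three carbons (C2–C4, with C15) can be inserted between its former olefinic carbons. The forward steps must differentiate the two olefins of 5, which their substitution and the allylic ether ensure.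

## Roads not taken

**Alternative 1:** Cut C4–C5 and C1–C10 (Robinson annulation, the obvious route). Dihydrocarvone A1 would be annulated with a vinyl ketone to octalone A2. Dissolving-metal reduction with carboxylation of the enolate would give the trans β-keto ester A3, followed by enol triflate formation, reduction of the triflate and reduction of the ester. The Michael step attacks the enolate of A1 axially and puts the chain cis to the C7 substituent, so the wrong C10 epimer dominates unless a chiral amine auxiliary is added. Four functional-group steps are then spent erasing a C3 carbonyl that the target does not have. The chosen plan forms C3=C4 and C15 in the ring-forming step and takes C10 from the cycloaddition geometry.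

**Alternative 2:** Cut C5–C10 only, inside a ten-membered ring (biomimetic transannular cyclisation). The (E,E)-germacradiene A4 would be protonated at C1 and the C10 cation captured by C5 to give the trans-fused eudesmyl C4 cation. The stereochemistry is reliable, but the C4 cation loses a proton towards C3, C5 and C15 without control, and with oxygen on C15 a hydride shift to the aldehyde competes. The functionalised (E,E)-cyclodecadiene is also harder to make than the target itself. The Diels–Alder plan has no cationic intermediate and fixes the double bond by the pericyclic mechanism.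

**Alternative 3:** Cut C3=C4 (ring-closing metathesis of diene A5 with second-generation Grubbs catalyst). The ring closure would be dependable, but A5 already contains all three stereocentres, so the metathesis solves none of the stereochemical problem. C10 would again come from an enolate alkylation with the wrong facial preference, and C5 from a separate reduction or addition. The chosen key step starts from a precursor with one stereocentre and creates the other two.

Key step: step 9

Remark: [bis(2,2,2-trifluoroethoxy)phosphoryl]acetic acid (15) is taken as a stock reagent, being the free acid of the commercial Still–Gennari phosphonate. The two epoxide carbons of 6 and the carbinol carbons of 7 are left undefined because step 4 destroys them. All operations from step 11 on are run with exclusion of light.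

## Route

Step 1
Reactants: 1 (R)-(+)-limonene
Product: 4 2-[(1R)-4-methylcyclohex-3-en-1-yl]prop-2-en-1-ol, via allyllithium 2 (not isolated), via allylboronate 3 (not isolated)
Conditions: n-BuLi, TMEDA, hexane, rt; B(OMe)3, THF, −78 °C → rt; H2O2, NaOH aq, 0 °C
Reagents that add atoms: hydrogen peroxide, OO (hydroxyl oxygen of 4); n-butyllithium, CCCC[Li] (lithium of 2 only); trimethyl borate, COB(OC)OC (boron and methoxy groups of 3 only)
Why: Allylic metalation of limonene with n-BuLi·TMEDA takes place at the isopropenyl methyl and gives a 2-substituted allyl anion with two equivalent CH2 termini, so borylation and oxidation (C–B to C–O with retention) can only give the primary allylic alcohol; the stereocentre is not involved.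

Step 2
Reactants: 4 2-[(1R)-4-methylcyclohex-3-en-1-yl]prop-2-en-1-ol
Product: 5 1-methoxy-4-({[2-((1R)-4-methylcyclohex-3-en-1-yl)prop-2-en-1-yl]oxy}methyl)benzene
Conditions: NaH, 4-methoxybenzyl chloride, n-Bu4NI (cat.), THF/DMF, 0 °C → rt
Reagents that add atoms: 4-methoxybenzyl chloride, COc1ccc(CCl)cc1
Why: Williamson etherification of the primary alkoxide; the PMB ether masks the C12 oxygen through the organometallic and thermal steps and is later removed by DDQ without acid or base.

Step 3
Reactants: 5 1-methoxy-4-({[2-((1R)-4-methylcyclohex-3-en-1-yl)prop-2-en-1-yl]oxy}methyl)benzene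
Product: 6 (4R)-4-{3-[(4-methoxyphenyl)methoxy]prop-1-en-2-yl}-1-methyl-7-oxabicyclo[4.1.0]heptane (both epoxide diastereomers)
Conditions: mCPBA, NaHCO3, CH2Cl2, 0 °C
Reagents that add atoms: 3-chloroperbenzoic acid, OOC(=O)c1cccc(Cl)c1
Why: Prilezhaev epoxidation; the trisubstituted ring olefin is far more nucleophilic than the 1,1-disubstituted olefin carrying an inductively withdrawing allylic ether, and both epoxide diastereomers serve because the two carbons become carbonyls in step 4.

Step 4
Reactants: 6 (4R)-4-{3-[(4-methoxyphenyl)methoxy]prop-1-en-2-yl}-1-methyl-7-oxabicyclo[4.1.0]heptane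
Product: 8 (3R)-3-{3-[(4-methoxyphenyl)methoxy]prop-1-en-2-yl}-6-oxoheptanal, via diol 7 (not isolated)
Conditions: H5IO6, THF/H2O, 0 °C → rt
Reagents that add atoms: water, O
Why: Periodic acid opens the epoxide to the trans-diol and cleaves it at once (Malaprade glycol cleavage) to the methyl ketone (future C10 with C14) and the aldehyde (future C5); the stereocentre (future C7) is β to the aldehyde and γ to the ketone and cannot epimerise.

Step 5
Reactants: 8 (3R)-3-{3-[(4-methoxyphenyl)methoxy]prop-1-en-2-yl}-6-oxoheptanal
Product: 9 (5R)-8,8-dibromo-5-{3-[(4-methoxyphenyl)methoxy]prop-1-en-2-yl}oct-7-en-2-one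
Conditions: CBr4, PPh3, CH2Cl2, 0 °C
Reagents that add atoms: carbon tetrabromide, BrC(Br)(Br)Br
Why: Ramirez dibromo-olefination (first stage of the Corey–Fuchs sequence); Ph3P=CBr2 condenses with the aldehyde much faster than with the methyl ketone at 0 °C, and the gem-dibromide carries both future substituents of C4.

Step 6
Reactants: 9 (5R)-8,8-dibromo-5-{3-[(4-methoxyphenyl)methoxy]prop-1-en-2-yl}oct-7-en-2-one
Product: 10 (5R,7Z)-8-bromo-5-{3-[(4-methoxyphenyl)methoxy]prop-1-en-2-yl}deca-7,9-dien-2-one
Conditions: CH2=CHSnBu3, Pd2(dba)3 (cat.), P(2-furyl)3, toluene, 100 °C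
Reagents that add atoms: tributyl(vinyl)stannane, C=C[Sn](CCCC)(CCCC)CCCC
Why: Stille coupling; zerovalent palladium inserts first into the less hindered C–Br bond trans to the alkyl chain and couples with retention, so the vinyl group (C3=C2) enters trans to C6, which is the diene geometry that lets the tether reach the s-cis diene.

Step 7
Reactants: 10 (5R,7Z)-8-bromo-5-{3-[(4-methoxyphenyl)methoxy]prop-1-en-2-yl}deca-7,9-dien-2-one
Product: 11 (5R,7Z)-8-bromo-5-{3-[(4-methoxyphenyl)methoxy]prop-1-en-2-yl}-2-methyldeca-1,7,9-triene
Conditions: Ph3PCH3Br, KOt-Bu, THF, 0 °C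
Reagents that add atoms: methyltriphenylphosphonium bromide, C[P+](c1ccccc1)(c1ccccc1)c1ccccc1.[Br-]
Why: Wittig methylenation of the methyl ketone gives the 1,1-disubstituted olefin C10(=C1H2)–C14; the unstabilised ylide adds to the ketone without touching the vinyl bromide, and no stereocentre is α to the carbonyl.

Step 8
Reactants: 11 (5R,7Z)-8-bromo-5-{3-[(4-methoxyphenyl)methoxy]prop-1-en-2-yl}-2-methyldeca-1,7,9-triene
Product: 13 (2Z,5R)-2-ethenyl-5-{3-[(4-methoxyphenyl)methoxy]prop-1-en-2-yl}-8-methylnona-2,8-dien-1-ol, via dienyllithium 12 (not isolated)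
Conditions: t-BuLi, Et2O, −78 °C; then CH2O (from paraformaldehyde), −78 → 0 °C
Reagents that add atoms: formaldehyde, C=O; tert-butyllithium, [Li]C(C)(C)C (lithium of 12 only)
Why: Bromine–lithium exchange of the vinyl bromide at −78 °C is faster than addition to the olefins and gives a configurationally stable dienyllithium that adds to formaldehyde with retention, so C15 enters cis to C6 as a free CH2OH.

Step 9
Reactants: 13 (2Z,5R)-2-ethenyl-5-{3-[(4-methoxyphenyl)methoxy]prop-1-en-2-yl}-8-methylnona-2,8-dien-1-ol
Product: 14 [(4aR,7R,8aR)-7-{3-[(4-methoxyphenyl)methoxy]prop-1-en-2-yl}-4a-methyl-3,4,4a,5,6,7,8,8a-octahydronaphthalen-1-yl]methanol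
Conditions: toluene (0.01 M), BHT, sealed tube, 200 °C
Reagents that add atoms: none
Why: Thermal type 1 intramolecular Diels–Alder reaction of a 1,7,9-decatriene: the C2=C3–C4=C5 diene (its s-cis form favoured by the C4 substituent) adds suprafacially to the 1,1-disubstituted C1=C10 olefin in one concerted step, forming C1–C2 and C5–C10. The closest known reaction type is the thermal cyclisation of 2-methyl-1,7,9-decatrienes bearing a substituent on the internal diene carbon, which gives angularly methylated Δ3-octalins. Ring A closes as the [4+2] ring itself; ring B closes through the C5–C10 bond as the four-carbon tether C6–C9 folds into a chair. C5 and C10 are set relative to each other by the choice between the extended (trans-fused) and the folded (cis-fused) transition state; the CH2OH group on C4, cis to C6, is pressed against the C6 hydrogens in the folded geometry and so acts as a steric directing group for trans fusion. Both centres are set relative to C7 by the chair tether, in which the branched allyl group on C7 sits equatorial; trans fusion with an equatorial C7 substituent is the 5R,7R,10R arrangement. The step therefore needs trans over cis fusion and one diene face over the other, and the substrate offers the C4 substituent for the first and the limonene-derived C7 centre for the second, while regiochemistry is fixed by the tether. The side-chain olefin cannot compete because only two atoms link it to the diene, and no Lewis acid is used because the allylic oxygens would ionise.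

Step 10
Reactants: 14 [(4aR,7R,8aR)-7-{3-[(4-methoxyphenyl)methoxy]prop-1-en-2-yl}-4a-methyl-3,4,4a,5,6,7,8,8a-octahydronaphthalen-1-yl]methanol; 15 [bis(2,2,2-trifluoroethoxy)phosphoryl]acetic acid
Product: 16 [(4aR,7R,8aR)-7-{3-[(4-methoxyphenyl)methoxy]prop-1-en-2-yl}-4a-methyl-3,4,4a,5,6,7,8,8a-octahydronaphthalen-1-yl]methyl 2-[bis(2,2,2-trifluoroethoxy)phosphoryl]acetate
Conditions: DCC, DMAP (cat.), CH2Cl2, 0 °C → rt
Reagents that add atoms: none
Why: Steglich esterification of the unhindered primary allylic alcohol; the acid is activated, not the alcohol, so no allylic transposition can occur.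

Step 11
Reactants: 16 the phosphonoacetate of step 10; 17 4-[(tert-butyldimethylsilyl)oxy]benzaldehyde
Product: 18 [(4aR,7R,8aR)-7-{3-[(4-methoxyphenyl)methoxy]prop-1-en-2-yl}-4a-methyl-3,4,4a,5,6,7,8,8a-octahydronaphthalen-1-yl]methyl (2Z)-3-{4-[(tert-butyldimethylsilyl)oxy]phenyl}prop-2-enoate
Conditions: KN(SiMe3)2, 18-crown-6, THF, −78 °C, dark
Reagents that add atoms: none
Why: Still–Gennari olefination; with the electron-poor bis(trifluoroethyl) phosphonate and a dissociated potassium counter-ion, elimination from the first-formed adduct outruns its equilibration and gives the kinetic (Z)-enoate, for which aromatic aldehydes are the best substrates.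

Step 12
Reactants: 18 the PMB-protected (Z)-cinnamate of step 11
Product: 19 [(4aR,7R,8aR)-7-(3-hydroxyprop-1-en-2-yl)-4a-methyl-3,4,4a,5,6,7,8,8a-octahydronaphthalen-1-yl]methyl (2Z)-3-{4-[(tert-butyldimethylsilyl)oxy]phenyl}prop-2-enoate
Conditions: DDQ, CH2Cl2/pH 7 buffer, 0 °C, dark
Reagents that add atoms: none
Why: Oxidative cleavage of the 4-methoxybenzyl ether (hydride abstraction, then hydrolysis of the oxocarbenium ion) at neutral pH; the aryl silyl ether, the electron-poor cinnamate and the allylic ester are inert to DDQ at 0 °C.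

Step 13
Reactants: 19 the C12 alcohol of step 12
Product: 20 [(4aR,7R,8aR)-4a-methyl-7-(3-oxoprop-1-en-2-yl)-3,4,4a,5,6,7,8,8a-octahydronaphthalen-1-yl]methyl (2Z)-3-{4-[(tert-butyldimethylsilyl)oxy]phenyl}prop-2-enoate
Conditions: Dess–Martin periodinane, NaHCO3, CH2Cl2, 0 °C, dark
Reagents that add atoms: none
Why: Dess–Martin oxidation of the primary allylic alcohol to the α-substituted acrolein under buffered, non-nucleophilic conditions; the enal is taken on without storage.

Step 14
Reactants: 20 the enal of step 13
Product: 21 2-[(2R,4aR,8aR)-8-{[((2Z)-3-{4-[(tert-butyldimethylsilyl)oxy]phenyl}prop-2-enoyl)oxy]methyl}-4a-methyl-1,2,3,4,4a,5,6,8a-octahydronaphthalen-2-yl]prop-2-enoic acid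
Conditions: NaClO2, NaH2PO4, 2-methyl-2-butene, t-BuOH/H2O, 0 °C, dark
Reagents that add atoms: sodium chlorite, [Na+].[O-]Cl=O
Why: Pinnick oxidation; chlorous acid converts the enal into the acid without epoxidising or isomerising olefins, 2-methyl-2-butene removes hypochlorous acid, and the phenol is still silylated so that ring chlorination is excluded.

Step 15
Reactants: 21 the silyl-protected acid of step 14
Product: 22 2-[(2R,4aR,8aR)-8-({[(2Z)-3-(4-hydroxyphenyl)prop-2-enoyl]oxy}methyl)-4a-methyl-1,2,3,4,4a,5,6,8a-octahydronaphthalen-2-yl]prop-2-enoic acid (CNP0183482.1)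
Conditions: HF·pyridine, THF/pyridine, 0 °C, dark
Reagents that add atoms: none
Why: Fluoride cleaves the aryl silyl ether; the acidic medium keeps the phenol protonated, which avoids the phenoxide that lowers the rotation barrier of the (Z)-cinnamate, and leaves the allylic ester and the acrylic acid alone.

## Compound list

1 | (R)-(+)-limonene, (4R)-1-methyl-4-(prop-1-en-2-yl)cyclohex-1-ene | CC1=CC[C@@H](CC1)C(C)=C | starting material
2 | {2-[(1R)-4-methylcyclohex-3-en-1-yl]prop-2-en-1-yl}lithium | CC1=CC[C@@H](CC1)C(=C)C[Li] | intermediate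
3 | dimethyl {2-[(1R)-4-methylcyclohex-3-en-1-yl]prop-2-en-1-yl}boronate | CC1=CC[C@@H](CC1)C(=C)CB(OC)OC | intermediate
4 | 2-[(1R)-4-methylcyclohex-3-en-1-yl]prop-2-en-1-ol | CC1=CC[C@@H](CC1)C(=C)CO | intermediate
5 | 1-methoxy-4-({[2-((1R)-4-methylcyclohex-3-en-1-yl)prop-2-en-1-yl]oxy}methyl)benzene | CC1=CC[C@@H](CC1)C(=C)COCc1ccc(OC)cc1 | intermediate
6 | (4R)-4-{3-[(4-methoxyphenyl)methoxy]prop-1-en-2-yl}-1-methyl-7-oxabicyclo[4.1.0]heptane (epoxide diastereomers) | CC12OC1C[C@@H](CC2)C(=C)COCc1ccc(OC)cc1 | intermediate
7 | (4R)-4-{3-[(4-methoxyphenyl)methoxy]prop-1-en-2-yl}-1-methylcyclohexane-1,2-diol (trans-diol, diastereomers) | CC1(O)C(O)C[C@@H](CC1)C(=C)COCc1ccc(OC)cc1 | intermediate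
8 | (3R)-3-{3-[(4-methoxyphenyl)methoxy]prop-1-en-2-yl}-6-oxoheptanal | O=CC[C@@H](CCC(C)=O)C(=C)COCc1ccc(OC)cc1 | intermediate
9 | (5R)-8,8-dibromo-5-{3-[(4-methoxyphenyl)methoxy]prop-1-en-2-yl}oct-7-en-2-one | BrC(Br)=CC[C@@H](CCC(C)=O)C(=C)COCc1ccc(OC)cc1 | intermediate
10 | (5R,7Z)-8-bromo-5-{3-[(4-methoxyphenyl)methoxy]prop-1-en-2-yl}deca-7,9-dien-2-one | C=C/C(Br)=C/C[C@@H](CCC(C)=O)C(=C)COCc1ccc(OC)cc1 | intermediate
11 | (5R,7Z)-8-bromo-5-{3-[(4-methoxyphenyl)methoxy]prop-1-en-2-yl}-2-methyldeca-1,7,9-triene | C=C/C(Br)=C/C[C@@H](CCC(C)=C)C(=C)COCc1ccc(OC)cc1 | intermediate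
12 | (5R,7E)-8-lithio-5-{3-[(4-methoxyphenyl)methoxy]prop-1-en-2-yl}-2-methyldeca-1,7,9-triene | C=C/C([Li])=C/C[C@@H](CCC(C)=C)C(=C)COCc1ccc(OC)cc1 | intermediate
13 | (2Z,5R)-2-ethenyl-5-{3-[(4-methoxyphenyl)methoxy]prop-1-en-2-yl}-8-methylnona-2,8-dien-1-ol | C=C/C(CO)=C/C[C@@H](CCC(C)=C)C(=C)COCc1ccc(OC)cc1 | intermediate
14 | [(4aR,7R,8aR)-7-{3-[(4-methoxyphenyl)methoxy]prop-1-en-2-yl}-4a-methyl-3,4,4a,5,6,7,8,8a-octahydronaphthalen-1-yl]methanol | C=C(COCc1ccc(OC)cc1)[C@@H]1CC[C@@]2(C)CCC=C(CO)[C@@H]2C1 | intermediate
15 | [bis(2,2,2-trifluoroethoxy)phosphoryl]acetic acid | OC(=O)CP(=O)(OCC(F)(F)F)OCC(F)(F)F | starting material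
16 | [(4aR,7R,8aR)-7-{3-[(4-methoxyphenyl)methoxy]prop-1-en-2-yl}-4a-methyl-3,4,4a,5,6,7,8,8a-octahydronaphthalen-1-yl]methyl 2-[bis(2,2,2-trifluoroethoxy)phosphoryl]acetate | C=C(COCc1ccc(OC)cc1)[C@@H]1CC[C@@]2(C)CCC=C(COC(=O)CP(=O)(OCC(F)(F)F)OCC(F)(F)F)[C@@H]2C1 | intermediate
17 | 4-[(tert-butyldimethylsilyl)oxy]benzaldehyde | CC(C)(C)[Si](C)(C)Oc1ccc(C=O)cc1 | starting material
18 | [(4aR,7R,8aR)-7-{3-[(4-methoxyphenyl)methoxy]prop-1-en-2-yl}-4a-methyl-3,4,4a,5,6,7,8,8a-octahydronaphthalen-1-yl]methyl (2Z)-3-{4-[(tert-butyldimethylsilyl)oxy]phenyl}prop-2-enoate | C=C(COCc1ccc(OC)cc1)[C@@H]1CC[C@@]2(C)CCC=C(COC(=O)/C=C\c3ccc(O[Si](C)(C)C(C)(C)C)cc3)[C@@H]2C1 | intermediate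
19 | [(4aR,7R,8aR)-7-(3-hydroxyprop-1-en-2-yl)-4a-methyl-3,4,4a,5,6,7,8,8a-octahydronaphthalen-1-yl]methyl (2Z)-3-{4-[(tert-butyldimethylsilyl)oxy]phenyl}prop-2-enoate | C=C(CO)[C@@H]1CC[C@@]2(C)CCC=C(COC(=O)/C=C\c3ccc(O[Si](C)(C)C(C)(C)C)cc3)[C@@H]2C1 | intermediate
20 | [(4aR,7R,8aR)-4a-methyl-7-(3-oxoprop-1-en-2-yl)-3,4,4a,5,6,7,8,8a-octahydronaphthalen-1-yl]methyl (2Z)-3-{4-[(tert-butyldimethylsilyl)oxy]phenyl}prop-2-enoate | C=C(C=O)[C@@H]1CC[C@@]2(C)CCC=C(COC(=O)/C=C\c3ccc(O[Si](C)(C)C(C)(C)C)cc3)[C@@H]2C1 | intermediate
21 | 2-[(2R,4aR,8aR)-8-{[((2Z)-3-{4-[(tert-butyldimethylsilyl)oxy]phenyl}prop-2-enoyl)oxy]methyl}-4a-methyl-1,2,3,4,4a,5,6,8a-octahydronaphthalen-2-yl]prop-2-enoic acid | C=C(C(=O)O)[C@@H]1CC[C@@]2(C)CCC=C(COC(=O)/C=C\c3ccc(O[Si](C)(C)C(C)(C)C)cc3)[C@@H]2C1 | intermediate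
22 | 2-[(2R,4aR,8aR)-8-({[(2Z)-3-(4-hydroxyphenyl)prop-2-enoyl]oxy}methyl)-4a-methyl-1,2,3,4,4a,5,6,8a-octahydronaphthalen-2-yl]prop-2-enoic acid | C=C(C(=O)O)[C@@H]1CC[C@@]2(C)CCC=C(COC(=O)/C=C\c3ccc(O)cc3)[C@@H]2C1 | target

## Step count and least certain steps

Total steps: 15. Longest linear sequence: 15 (1 → 22); 15 and 17 are purchased.

**Step 9 (key step).** The most likely failure is insufficient preference for the extended over the folded transition state, which would give poor ring-fusion selectivity. Incomplete equatorial control by C7, slow conversion of the unactivated olefin and thermal oligomerisation are further risks. A reversible Cope shift across C6–C7 (the C4=C5/C11=C13 1,5-diene) is conceivable but is uphill and should be much slower than the cycloaddition. The fallback sets out from 11 and returns at 14. The bromotriene 11 is cyclised itself under the same thermal regime. Bromine on C4 is the classical steric directing group for trans-fused decalins in this reaction class, and it is rigid, lying in the diene plane with no rotamer that relieves the clash in the folded geometry. This gives (4aS,7R,8aR)-1-bromo-7-{3-[(4-methoxyphenyl)methoxy]prop-1-en-2-yl}-4a-methyl-3,4,4a,5,6,7,8,8a-octahydronaphthalene F1. Bromine–lithium exchange on F1 (t-BuLi, −78 °C) and trapping with formaldehyde then installs C15 on the finished ring and gives 14. The control element changes from the CH2OH group to the halogen, and the C4–C15 bond is formed after, not before, the ring construction.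

**Step 8.** The most likely failure is proton quench of the dienyllithium or carbolithiation of the diene competing with the exchange, with partial loss of the C4=C5 geometry. The fallback sets out from 8 and returns at 13, and needs no organolithium. Olefination of 8 with the α-bromo analogue of the Still–Gennari phosphonate (KOt-Bu, 18-crown-6, −78 °C) gives methyl (2E,5R)-2-bromo-5-{3-[(4-methoxyphenyl)methoxy]prop-1-en-2-yl}-8-oxonon-2-enoate F2, with the chain cis to the ester. Stille vinylation with retention gives methyl (2Z,5R)-2-ethenyl-5-{3-[(4-methoxyphenyl)methoxy]prop-1-en-2-yl}-8-oxonon-2-enoate F3. Wittig methylenation of the ketone gives methyl (2Z,5R)-2-ethenyl-5-{3-[(4-methoxyphenyl)methoxy]prop-1-en-2-yl}-8-methylnona-2,8-dienoate F4, and reduction with i-Bu2AlH at −78 °C gives 13. C15 arrives as the ester carbon.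

**Step 1.** The most likely failure is incomplete or unselective metalation (ring allylic positions) and low recovery through borylation and oxidation. The fallback sets out from 1 and returns at 6. The ring olefin is epoxidised first (mCPBA) to (4R)-1-methyl-4-(prop-1-en-2-yl)-7-oxabicyclo[4.1.0]heptane F5. The isopropenyl group is then the only olefin and undergoes ene-type allylic chlorination with hypochlorous acid (NaOCl, CeCl3·7H2O, CH2Cl2/H2O) to (4R)-4-(3-chloroprop-1-en-2-yl)-1-methyl-7-oxabicyclo[4.1.0]heptane F6. Displacement of the allylic chloride with sodium 4-methoxybenzyl oxide gives 6.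

**Step 11.** The most likely failure is erosion of Z selectivity through reversible addition to the electron-rich aldehyde, or base-induced side reactions of the phosphonoacetate. The fallback sets out from 14 and returns at 18, and makes the Z bond by syn addition of hydrogen. 3-{4-[(tert-Butyldimethylsilyl)oxy]phenyl}prop-2-ynoic acid F7 (from commercial tert-butyl(4-ethynylphenoxy)dimethylsilane by lithiation and carboxylation) is coupled to 14 (DCC, DMAP) to give [(4aR,7R,8aR)-7-{3-[(4-methoxyphenyl)methoxy]prop-1-en-2-yl}-4a-methyl-3,4,4a,5,6,7,8,8a-octahydronaphthalen-1-yl]methyl 3-{4-[(tert-butyldimethylsilyl)oxy]phenyl}prop-2-ynoate F8. Semi-hydrogenation over lead-poisoned Pd/CaCO3 with quinoline then gives 18.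

## Further compounds

F1 | step 9 | (4aS,7R,8aR)-1-bromo-7-{3-[(4-methoxyphenyl)methoxy]prop-1-en-2-yl}-4a-methyl-3,4,4a,5,6,7,8,8a-octahydronaphthalene | C=C(COCc1ccc(OC)cc1)[C@@H]1CC[C@@]2(C)CCC=C(Br)[C@@H]2C1
F2 | step 8 | methyl (2E,5R)-2-bromo-5-{3-[(4-methoxyphenyl)methoxy]prop-1-en-2-yl}-8-oxonon-2-enoate | COC(=O)/C(Br)=C\C[C@@H](CCC(C)=O)C(=C)COCc1ccc(OC)cc1
F3 | step 8 | methyl (2Z,5R)-2-ethenyl-5-{3-[(4-methoxyphenyl)methoxy]prop-1-en-2-yl}-8-oxonon-2-enoate | COC(=O)/C(C=C)=C\C[C@@H](CCC(C)=O)C(=C)COCc1ccc(OC)cc1
F4 | step 8 | methyl (2Z,5R)-2-ethenyl-5-{3-[(4-methoxyphenyl)methoxy]prop-1-en-2-yl}-8-methylnona-2,8-dienoate | COC(=O)/C(C=C)=C\C[C@@H](CCC(C)=C)C(=C)COCc1ccc(OC)cc1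
F5 | step 1 | (4R)-1-methyl-4-(prop-1-en-2-yl)-7-oxabicyclo[4.1.0]heptane (epoxide diastereomers) | CC12OC1C[C@@H](CC2)C(C)=C
F6 | step 1 | (4R)-4-(3-chloroprop-1-en-2-yl)-1-methyl-7-oxabicyclo[4.1.0]heptane (epoxide diastereomers) | CC12OC1C[C@@H](CC2)C(=C)CCl
F7 | step 11 | 3-{4-[(tert-butyldimethylsilyl)oxy]phenyl}prop-2-ynoic acid | CC(C)(C)[Si](C)(C)Oc1ccc(C#CC(=O)O)cc1
F8 | step 11 | [(4aR,7R,8aR)-7-{3-[(4-methoxyphenyl)methoxy]prop-1-en-2-yl}-4a-methyl-3,4,4a,5,6,7,8,8a-octahydronaphthalen-1-yl]methyl 3-{4-[(tert-butyldimethylsilyl)oxy]phenyl}prop-2-ynoate | C=C(COCc1ccc(OC)cc1)[C@@H]1CC[C@@]2(C)CCC=C(COC(=O)C#Cc3ccc(O[Si](C)(C)C(C)(C)C)cc3)[C@@H]2C1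
A1 | alternative 1 | (5R)-2-methyl-5-(prop-1-en-2-yl)cyclohexan-1-one (dihydrocarvone, C2 epimers) | CC1CC[C@H](CC1=O)C(C)=C
A2 | alternative 1 | (4aS,7R)-4a-methyl-7-(prop-1-en-2-yl)-4,4a,5,6,7,8-hexahydronaphthalen-2(3H)-one | C=C(C)[C@@H]1CC[C@@]2(C)CCC(=O)C=C2C1
A3 | alternative 1 | methyl 4a-methyl-2-oxo-7-(prop-1-en-2-yl)decahydronaphthalene-1-carboxylate (trans-fused, configuration of the target at C4a, C7 and C8a) | C=C(C)[C@@H]1CC[C@@]2(C)CCC(=O)C(C(=O)OC)[C@@H]2C1
A4 | alternative 2 | methyl (1(10)E,4Z)-15-hydroxygermacra-1(10),4,11(13)-trien-12-oate (C7 as in the target) | C/C1=C\CC/C(CO)=C/C[C@@H](CC1)C(=C)C(=O)OC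
A5 | alternative 3 | 2-[2-(but-3-en-1-yl)-2-methyl-5-(prop-1-en-2-yl)cyclohexyl]prop-2-en-1-ol (ring configuration of the target at C5, C7 and C10) | C=C(C)[C@@H]1CC[C@@](C)(CCC=C)[C@H](C(=C)CO)C1
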